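**Plan**

1. Locants: ring C1 (bears the side chain), C2 (CH2), C3, C4 (C–CH3), C5, C6; side chain C7(=C14H2)–C8–C9H2–C10–C11Me2.
2. Retrosynthesis: remove the silyl ethers and the C10 angelate, cut C9–C10 (aldol, C8 at the ketone level), take the C8 ketone/C9 methyl back to an isopropenyl group, then take the ring C–O bonds (C5 ester, C3, C4, C6) back to (S)-carvone. The C10–C11 piece comes from methyl 2-hydroxyisobutyrate.
3. Enabling feature: C9 is a CH2 between two oxygenated carbons. C8 is allylic to the C7=C14 exo-methylene, so as a ketone it is a vinyl methyl ketone that can enolise only towards C9. C10 carries the fully substituted C11, so its aldehyde has no α-hydrogen.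
4. Forward: no ring is formed. The carvone ring is oxygenated (C6, then C5, C4, C3), the isopropenyl group becomes the C7(=C14)–C8(=O)–C9H3 ketone, the chain is joined at C9–C10, then C8 is reduced, C10 acylated and all silyl groups removed.
5. Chiral-pool mapping and stereocontrol: carvone C1(=O) becomes ring C5 (angelate carbon), C2–CH3 becomes C4, C3 stays C3, C6 stays C6, C5 becomes C1. C1 comes from carvone, C6 from kinetic protonation, C5 from Luche reduction, C4 from OH-directed epoxidation, C3 from trans-diaxial epoxide opening, C10 from the chiral boron reagent, C8 from 1,3-anti reduction.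

Key step: step 13

Assumption: the enantiomer of Ipc2BCl in step 13 is chosen so that the methyl ketone enolate attacks the aldehyde Re face, as needed here.

**Route**

Step 1
Reactants: 1 (S)-(+)-carvone
Product: 3 trans-6-(tert-butyldimethylsilyloxy)carvone, via TBS dienol ether 2 (not isolated)
Conditions: LDA, THF, −78 °C; TBSCl, DMPU, −78 → 0 °C; then mCPBA, NaHCO3, CH2Cl2, −20 °C
Reagents that add atoms: tert-butyldimethylsilyl chloride CC(C)(C)[Si](C)(C)Cl; mCPBA OOC(=O)c1cccc(Cl)c1
Why: Rubottom oxidation: kinetic α′-deprotonation and O-silylation give the cross-conjugated dienol ether, whose enol C=C is oxidised by the peracid anti to the neighbouring isopropenyl group with silyl transfer to the new oxygen, so C6–O should form trans to the side chain (corrected in step 2).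

Step 2
Reactants: 3 trans-6-(tert-butyldimethylsilyloxy)carvone
Product: 5 cis-6-(tert-butyldimethylsilyloxy)carvone, via lithium enediolate 4 (not isolated)
Conditions: LDA, THF, −78 °C, 20 min; AcOH in THF, −78 °C
Reagents that add atoms: none
Why: Kinetic protonation of an enolate (Zimmerman-type contra-thermodynamic epimerisation): in the enediolate the C6 silyloxy group pushes the adjacent isopropenyl group pseudo-axial (A1,2 strain), so the proton should enter C6 anti to it and leave OTBS cis to the side chain.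

Step 3
Reactants: 5 cis-6-(tert-butyldimethylsilyloxy)carvone
Product: 6 all-cis allylic alcohol (1-OH, 6-OTBS and 5-isopropenyl on one face; carvone numbering)
Conditions: NaBH4, CeCl3·7H2O, MeOH, −78 °C
Reagents that add atoms: none
Why: Luche 1,2-reduction; hydride should add to the carbonyl face anti to both the C6–OTBS and the isopropenyl group, giving the carbinol (future ring C5) cis to both.

Step 4
Reactants: 6 all-cis allylic alcohol
Product: 7 epoxy alcohol (2,3-epoxide on the face of the hydroxyl)
Conditions: VO(acac)2 (cat.), t-BuOOH, CH2Cl2, 0 °C → rt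
Reagents that add atoms: tert-butyl hydroperoxide CC(C)(C)OO
Why: Hydroxyl-directed vanadium-catalysed epoxidation delivers oxygen to the ring alkene syn to the allylic OH and leaves the isopropenyl alkene alone, as with cis-carveol; this sets the future C4–O cis to C5–O.

Step 5
Reactants: 7 epoxy alcohol
Product: 8 epoxy angelate
Conditions: angelic acid, 2,4,6-trichlorobenzoyl chloride, Et3N, THF, rt, filter; then 7, toluene, 75 °C (no DMAP)
Reagents that add atoms: angelic acid C/C=C(/C)C(=O)O
Why: Yamaguchi esterification of the only free hydroxyl through the mixed anhydride, a DMAP-free protocol used for angelates because it keeps the Z geometry.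

Step 6
Reactants: 8 epoxy angelate
Product: 9 C3,C4-diol (C3–OH trans to the tertiary C4–OH; C5 angelate; C6 OTBS)
Conditions: HClO4 (cat., aq.), THF, 0 °C
Reagents that add atoms: water O
Why: Acid-catalysed trans-diaxial (Fürst–Plattner) epoxide hydrolysis: water should attack the secondary carbon C3 anti to the epoxide oxygen, as in the hydrolysis of trans-limonene oxide, and the acyloxy group at C5 further disfavours ionisation at C4.

Step 7
Reactants: 9 C3,C4-diol
Product: 10 C3-O-TES C4-O-TMS ether
Conditions: TESOTf (1.2 equiv), 2,6-lutidine, CH2Cl2, −78 °C; then TMSOTf (2 equiv), −78 → 0 °C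
Reagents that add atoms: triethylsilyl triflate CC[Si](CC)(CC)OS(=O)(=O)C(F)(F)F; trimethylsilyl triflate C[Si](C)(C)OS(=O)(=O)C(F)(F)F
Why: Silyl triflate silylation, with the larger group on the secondary and the smallest on the crowded tertiary hydroxyl, so that no OH remains for the boron-mediated step.

Step 8
Reactants: 10 C3-O-TES C4-O-TMS ether
Product: 12 enal (C8 aldehyde), via primary allylic alcohol 11 (not isolated)
Conditions: SeO2 (cat.), t-BuOOH, CH2Cl2, rt; then Dess–Martin periodinane, NaHCO3, CH2Cl2, 0 °C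
Reagents that add atoms: tert-butyl hydroperoxide CC(C)(C)OO
Why: SeO2-catalysed allylic hydroxylation (ene/[2,3] sequence) of the only electron-rich alkene at its methyl group, then Dess–Martin oxidation to the 2-substituted acrolein; the electron-poor angelate alkene should not react.

Step 9
Reactants: 12 enal
Product: 13 secondary allylic alcohol (C8 epimer mixture)
Conditions: MeMgBr, THF, −78 °C
Reagents that add atoms: methylmagnesium bromide C[Mg]Br
Why: Grignard 1,2-addition to the aldehyde, faster at −78 °C than attack on the hindered conjugated ester; the new carbinol centre is not controlled and is removed in step 10.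

Step 10
Reactants: 13 secondary allylic alcohol
Product: 14 vinyl methyl ketone (C8 ketone, C9 methyl)
Conditions: Dess–Martin periodinane, NaHCO3, CH2Cl2, 0 °C → rt
Reagents that add atoms: none
Why: Dess–Martin oxidation of the allylic alcohol under buffered, non-basic conditions that spare the silyl ethers and the angelate.

Step 11
Reactants: 15 methyl 2-hydroxy-2-methylpropanoate
Product: 16 methyl 2-methyl-2-(triethylsilyloxy)propanoate
Conditions: TESOTf, 2,6-lutidine, CH2Cl2, 0 °C
Reagents that add atoms: triethylsilyl triflate CC[Si](CC)(CC)OS(=O)(=O)C(F)(F)F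
Why: Silyl triflate silylation of a tertiary hydroxyl.

Step 12
Reactants: 16 methyl 2-methyl-2-(triethylsilyloxy)propanoate
Product: 17 2-methyl-2-(triethylsilyloxy)propanal
Conditions: DIBAL-H, CH2Cl2, −78 °C; Rochelle salt work-up
Reagents that add atoms: none
Why: DIBAL-H partial reduction of a hindered α-silyloxy ester stops at the aluminium hemiacetal at −78 °C and gives the aldehyde on work-up.

Step 13
Reactants: 14 vinyl methyl ketone; 17 2-methyl-2-(triethylsilyloxy)propanal
Product: 20 (10R)-β-hydroxy ketone, via boron enolate 18 (not isolated), via boron aldolate 19 (not isolated)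
Conditions: Ipc2BCl (whichever enantiomer delivers the (10R)-alcohol), Et3N, Et2O, 0 °C, 1 h; then 17 (2.5 equiv), −78 → −20 °C; MeOH, pH 7 buffer
Reagents that add atoms: none
Why: Et3N/Ipc2BCl soft-enolises 14 at its only enolisable carbon (the methyl group C9, since C7 is sp2); aldehyde 17, which has no α-hydrogen, binds to boron and C9–C10 forms through a cyclic six-membered boron aldol transition state. The closest known reaction type is the Paterson aldol of diisopinocampheylboron enolates of methyl ketones with aldehydes. No ring is closed. The new stereocentre C10 is set by the isopinocampheyl ligands (reagent control, Re-face attack on the aldehyde), because the ring stereocentres are remote and insulated by the sp2 carbon C7. The step needs site-selective enolisation, 1,2- rather than conjugate addition, and aldehyde face selectivity; the first is secured by the absence of any other α-hydrogen in either partner, the second by the closed transition state and the α-branched enone, the third by the reagent. The C10 hydroxyl then directs the reduction at C8 in step 14, so this one union fixes the whole C8/C10 1,3-anti array.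

Step 14
Reactants: 20 (10R)-β-hydroxy ketone
Product: 21 (8R,10R)-anti-1,3-diol
Conditions: Me4NBH(OAc)3, MeCN/AcOH (1:1), −30 °C
Reagents that add atoms: none
Why: Evans–Saksena reduction: hydride is delivered internally from boron bound to the C10 hydroxyl through a chair-like transition state, which should set C8 anti to C10; the reagent does not reduce the ester or add 1,4 to the enone.

Step 15
Reactants: 21 (8R,10R)-anti-1,3-diol
Product: 22 C8-O-TES ether (C10–OH free)
Conditions: TESCl (1.2 equiv), imidazole, CH2Cl2, −20 °C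
Reagents that add atoms: triethylsilyl chloride CC[Si](CC)(CC)Cl
Why: Kinetic monosilylation; the allylic C8 hydroxyl is far more accessible than the C10 hydroxyl, which sits next to the fully substituted C11 bearing OTES.

Step 16
Reactants: 22 C8-O-TES ether
Product: 23 fully silylated 5,10-bis-angelate
Conditions: angelic acid, 2,4,6-trichlorobenzoyl chloride, Et3N, THF, rt, filter; then 22, toluene, 75–80 °C (no DMAP)
Reagents that add atoms: angelic acid C/C=C(/C)C(=O)O
Why: Yamaguchi esterification of the one remaining hydroxyl under the DMAP-free conditions that keep the Z geometry of the angelate.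

Step 17
Reactants: 23 fully silylated 5,10-bis-angelate
Product: 24 target CNP0108485.1
Conditions: HF·pyridine, pyridine/THF, 0 °C → rt
Reagents that add atoms: none
Why: Global desilylation with buffered HF·pyridine removes the TMS, TES and TBS ethers; the mildly acidic fluoride medium avoids the base-induced acyl migration that a polyol diester would risk, and no stereocentre is touched.

**Compound list**

1 | (S)-(+)-carvone, (5S)-2-methyl-5-(prop-1-en-2-yl)cyclohex-2-en-1-one | CC(=C)[C@H]1CC=C(C)C(=O)C1 | starting material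
2 | TBS dienol ether of 1 (1-silyloxycyclohexa-1,5-diene; C1=C6 and C2=C3 of carvone) | CC(=C)[C@H]1CC=C(C)C(O[Si](C)(C)C(C)(C)C)=C1 | intermediate (not isolated)
3 | trans-6-(tert-butyldimethylsilyloxy)carvone (OTBS trans to isopropenyl) | CC(=C)[C@H]1CC=C(C)C(=O)[C@@H]1O[Si](C)(C)C(C)(C)C | intermediate
4 | lithium enediolate of 3 (C1–OLi, C6–OTBS, C1=C6) | CC(=C)[C@H]1CC=C(C)C(O[Li])=C1O[Si](C)(C)C(C)(C)C | intermediate (not isolated)
5 | cis-6-(tert-butyldimethylsilyloxy)carvone (OTBS cis to isopropenyl) | CC(=C)[C@H]1CC=C(C)C(=O)[C@H]1O[Si](C)(C)C(C)(C)C | intermediate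
6 | 6-(tert-butyldimethylsilyloxy)-2-methyl-5-(prop-1-en-2-yl)cyclohex-2-en-1-ol, 1-OH/6-OTBS/5-isopropenyl all cis | CC(=C)[C@H]1CC=C(C)[C@@H](O)[C@H]1O[Si](C)(C)C(C)(C)C | intermediate
7 | 2,3-epoxide of 6, epoxide oxygen cis to OH, OTBS and isopropenyl | CC(=C)[C@H]1C[C@H]2O[C@@]2(C)[C@@H](O)[C@H]1O[Si](C)(C)C(C)(C)C | intermediate
8 | angelate ((Z)-2-methylbut-2-enoate) of 7 | CC(=C)[C@H]1C[C@H]2O[C@@]2(C)[C@@H](OC(=O)/C(C)=C\C)[C@H]1O[Si](C)(C)C(C)(C)C | intermediate
9 | ring diol: C1 isopropenyl, C3–OH (trans to C4–OH), C4(CH3)–OH, C5 angelate, C6 OTBS (C4–O, C5–O, C6–O and C1 substituent cis) | CC(=C)[C@H]1C[C@H](O)[C@@](C)(O)[C@@H](OC(=O)/C(C)=C\C)[C@H]1O[Si](C)(C)C(C)(C)C | intermediate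
10 | 9 with C3–OTES and C4–OTMS | CC(=C)[C@H]1C[C@H](O[Si](CC)(CC)CC)[C@@](C)(O[Si](C)(C)C)[C@@H](OC(=O)/C(C)=C\C)[C@H]1O[Si](C)(C)C(C)(C)C | intermediate
11 | primary allylic alcohol (C7(=C14H2)–C8H2OH) | OCC(=C)[C@H]1C[C@H](O[Si](CC)(CC)CC)[C@@](C)(O[Si](C)(C)C)[C@@H](OC(=O)/C(C)=C\C)[C@H]1O[Si](C)(C)C(C)(C)C | intermediate (not isolated)
12 | enal (C7(=C14H2)–C8HO) | O=CC(=C)[C@H]1C[C@H](O[Si](CC)(CC)CC)[C@@](C)(O[Si](C)(C)C)[C@@H](OC(=O)/C(C)=C\C)[C@H]1O[Si](C)(C)C(C)(C)C | intermediate
13 | secondary allylic alcohol (C8–OH, C9 methyl; C8 epimer mixture) | CC(O)C(=C)[C@H]1C[C@H](O[Si](CC)(CC)CC)[C@@](C)(O[Si](C)(C)C)[C@@H](OC(=O)/C(C)=C\C)[C@H]1O[Si](C)(C)C(C)(C)C | intermediate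
14 | vinyl methyl ketone (C7(=C14H2)–C8(=O)–C9H3) | CC(=O)C(=C)[C@H]1C[C@H](O[Si](CC)(CC)CC)[C@@](C)(O[Si](C)(C)C)[C@@H](OC(=O)/C(C)=C\C)[C@H]1O[Si](C)(C)C(C)(C)C | intermediate
15 | methyl 2-hydroxy-2-methylpropanoate | COC(=O)C(C)(C)O | starting material
16 | methyl 2-methyl-2-(triethylsilyloxy)propanoate | COC(=O)C(C)(C)O[Si](CC)(CC)CC | intermediate
17 | 2-methyl-2-(triethylsilyloxy)propanal | O=CC(C)(C)O[Si](CC)(CC)CC | intermediate
18 | diisopinocampheylboron enolate of 14 (C8–O–B, C8=C9H2; the Ipc groups are written without stereodescriptors here and in 19) | C=C(OB(C2CC3CC(C2C)C3(C)C)C2CC3CC(C2C)C3(C)C)C(=C)[C@H]1C[C@H](O[Si](CC)(CC)CC)[C@@](C)(O[Si](C)(C)C)[C@@H](OC(=O)/C(C)=C\C)[C@H]1O[Si](C)(C)C(C)(C)C | intermediate (not isolated)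
19 | boron aldolate (C10–O–BIpc2, C8 ketone) | C=C(C(=O)C[C@@H](OB(C2CC3CC(C2C)C3(C)C)C2CC3CC(C2C)C3(C)C)C(C)(C)O[Si](CC)(CC)CC)[C@H]1C[C@H](O[Si](CC)(CC)CC)[C@@](C)(O[Si](C)(C)C)[C@@H](OC(=O)/C(C)=C\C)[C@H]1O[Si](C)(C)C(C)(C)C | intermediate (not isolated)
20 | (10R)-β-hydroxy ketone (C8 ketone, C10–OH, C11–OTES) | C=C(C(=O)C[C@@H](O)C(C)(C)O[Si](CC)(CC)CC)[C@H]1C[C@H](O[Si](CC)(CC)CC)[C@@](C)(O[Si](C)(C)C)[C@@H](OC(=O)/C(C)=C\C)[C@H]1O[Si](C)(C)C(C)(C)C | intermediate
21 | (8R,10R)-anti-1,3-diol | C=C([C@H](O)C[C@@H](O)C(C)(C)O[Si](CC)(CC)CC)[C@H]1C[C@H](O[Si](CC)(CC)CC)[C@@](C)(O[Si](C)(C)C)[C@@H](OC(=O)/C(C)=C\C)[C@H]1O[Si](C)(C)C(C)(C)C | intermediate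
22 | 21 with C8–OTES (C10–OH free) | C=C([C@H](O[Si](CC)(CC)CC)C[C@@H](O)C(C)(C)O[Si](CC)(CC)CC)[C@H]1C[C@H](O[Si](CC)(CC)CC)[C@@](C)(O[Si](C)(C)C)[C@@H](OC(=O)/C(C)=C\C)[C@H]1O[Si](C)(C)C(C)(C)C | intermediate
23 | fully silylated 5,10-bis-angelate (C3, C8, C11 OTES; C4 OTMS; C6 OTBS) | C=C([C@H](O[Si](CC)(CC)CC)C[C@@H](OC(=O)/C(C)=C\C)C(C)(C)O[Si](CC)(CC)CC)[C@H]1C[C@H](O[Si](CC)(CC)CC)[C@@](C)(O[Si](C)(C)C)[C@@H](OC(=O)/C(C)=C\C)[C@H]1O[Si](C)(C)C(C)(C)C | intermediate
24 | CNP0108485.1, (1R,3S,4R,5S,6S,8R,10R) in the locants above: C3, C4, C6, C8, C11 hydroxyls, C5 and C10 angelates, C7=C14 exo-methylene | C=C([C@H](O)C[C@@H](OC(=O)/C(C)=C\C)C(C)(C)O)[C@H]1C[C@H](O)[C@@](C)(O)[C@@H](OC(=O)/C(C)=C\C)[C@H]1O | target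

**Step count**

Total steps: 17. Longest linear sequence: 15 (steps 1–10 and 13–17); steps 11–12 make the aldehyde partner.

**Three steps most likely to fail**

Step 2. The proton may not discriminate the two faces of the enediolate well enough, the silyl group may shift between the two enediolate oxygens, or the cis ketone may drift back to trans before it is reduced. Fallback: invert C6 by SN2 at carbon instead of by protonation. Setting out from 3, buffered TBAF/AcOH would give trans-6-hydroxycarvone F1. Mitsunobu esterification (4-nitrobenzoic acid, PPh3, DIAD) would give, with inversion, cis-6-(4-nitrobenzoyloxy)carvone F2. Cold methanolysis (K2CO3, MeOH, 0 °C) would give cis-6-hydroxycarvone F3, and TBSCl/imidazole would return to the route at 5.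

Step 13. The isopinocampheyl ligands discriminate the aldehyde faces only moderately with methyl ketone enolates, so C10 may form as an epimer mixture; the hindered aldehyde may also add slowly. Fallback: move the chirality from the enolate metal to a Lewis acid on the aldehyde (Mukaiyama aldol). Setting out from 14, TMSOTf/Et3N would give the 2-(trimethylsilyloxy)-1,3-diene F4. Its addition to 17 under a tryptophan-derived oxazaborolidinone Lewis acid, followed by dilute acid, would return to the route at 20.

Step 16. Acylation of the neopentyl-type C10 hydroxyl may be slow, and forcing conditions may isomerise the activated angelate to the tiglate. Fallback: build the Z-enoate on the oxygen (Still–Gennari olefination). Setting out from 22, DCC/DMAP coupling with 2-[bis(2,2,2-trifluoroethoxy)phosphoryl]propanoic acid would give the phosphonate ester F5. KHMDS/18-crown-6 and acetaldehyde at −78 °C would form the (Z)-2-methylbut-2-enoate and return to the route at 23.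

**Further compounds**

F1 | step 2 | trans-6-hydroxycarvone | CC(=C)[C@H]1CC=C(C)C(=O)[C@@H]1O
F2 | step 2 | cis-6-(4-nitrobenzoyloxy)carvone | CC(=C)[C@H]1CC=C(C)C(=O)[C@H]1OC(=O)c2ccc(cc2)[N+](=O)[O-]
F3 | step 2 | cis-6-hydroxycarvone | CC(=C)[C@H]1CC=C(C)C(=O)[C@H]1O
F4 | step 13 | 2-(trimethylsilyloxy)-1,3-diene from 14 (C8–OTMS, C8=C9H2) | C=C(O[Si](C)(C)C)C(=C)[C@H]1C[C@H](O[Si](CC)(CC)CC)[C@@](C)(O[Si](C)(C)C)[C@@H](OC(=O)/C(C)=C\C)[C@H]1O[Si](C)(C)C(C)(C)C
F5 | step 16 | C10 2-[bis(2,2,2-trifluoroethoxy)phosphoryl]propanoate of 22 | C=C([C@H](O[Si](CC)(CC)CC)C[C@@H](OC(=O)C(C)P(=O)(OCC(F)(F)F)OCC(F)(F)F)C(C)(C)O[Si](CC)(CC)CC)[C@H]1C[C@H](O[Si](CC)(CC)CC)[C@@](C)(O[Si](C)(C)C)[C@@H](OC(=O)/C(C)=C\C)[C@H]1O[Si](C)(C)C(C)(C)C
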